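A small charge of D, 15 mM, is a catalyst, so I freeze [D] and fold it into a single number. Winter has twice the [E] of midnight and gives 34.9% of Q against 18.9% at 15.0 min, which is twice, so I take Q to form at a rate proportional to [E][X].

in all of them: D 15 mM
- midnight: J 0.10 M; E 0.10 M; run made earlier
- dawn: J 0.067 M; E 0.10 M; run made earlier
- dusk: J 0.15 M; E 0.10 M; run made earlier
- winter: J 0.10 M; E 0.20 M; run made earlier
- south-west: J 0.10 M (fed, over 0.800 h); E 0.100 M; all but J at the start; J goes in evenly over 0.800 h, the run ends at 1.0 h; time 1.0 h
- north-west: J 0.10 M; E 0.100 M (fed, over 0.800 h); a stirred flask in which E is dosed at a steady rate over 0.800 h without added volume, worked up at 1.0 h; time 1.0 h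
- north: J 0.10 M; E 0.100 M; one stirred flow tank at steady state, fed with the mixture as stated, mean residence time 1.0 h
- south-east: J 0.10 M; E 0.100 M; a closed flask charged with all of it at once and left for 1.0 h; time 1.0 h

- midnight (time / min: Q / %): 3.00: 2.8; 6.00: 6.6; 15.0: 18.9; 40.0: 38.5
- dawn (time / min: Q / %): 15.0: 20.5; 30.0: 32.8; 50.0: 44.7; 60.0: 49.7
- dusk (time / min: Q / %): 5.00: 5.8; 12.0: 14.7; 25.0: 26.2; 60.0: 40.6
- winter (time / min: Q / %): 15.0: 34.9; 30.0: 53.8; 50.0: 67.6; 60.0: 71.7

(scatter of a reading: 0.5 percentage points)

- the stated concentrations are those of everything mixed, before any reaction; amounts are the same in each set-up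
- reactions considered so far: X -> L; J + D -> D + X; E + D + X -> D + Q
- the feed brings no volume worth counting
- the earlier runs were made in a closed, stirred flask

1. the set-up with the highest amount of Q at the outlet or at the end, in percent of the J put in ("none" if the first two lie within 2 percentage points) (south-west / north-west / north / south-east / none)
2. amount of Q at the outlet or at the end, in percent of the J put in, south-west
3. amount of Q at the outlet or at the end, in percent of the J put in, north-west
4. amount of Q at the outlet or at the end, in percent of the J put in, north
5. amount of Q at the outlet or at the end, in percent of the J put in, south-east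

In midnight, Q climbs from 6.6% to 18.9% between 6.00 min and 15.0 min. I take [E] and X each as the charge less Q, and so read

kq = 0.180 /M/min,

the Q-rate constant: Q's rate divided by [E][X], a pseudo-second-order constant at this [D]. I leave out X → L, so I expect the shares below to stand high; they are rough reckonings, not forecasts of the flask.

Now I turn the way of adding. With the charge in at once (south-east), the dose is

θ = kq[E]t = 1.08, and Q = θ/(1 + θ) = 51.9%.

Feeding J (south-west) or E (north-west) evenly delays the mean arrival by half the dosing time, which leaves 0.600 h of clock:

θ = 0.646, and Q = 39.3%.

The tank (north) holds the outlet mixture throughout, and its balance gives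

Q = 39.5%.

The forecast expects south-east to win, on the ground that “X should meet high E early”. It gives 35% for south-west, 31.5% for north-west, 33% for north and 46% for south-east.

The flasks give 34.3%, 32.3%, 33.7% and 46.1% in that order, so south-east stands highest, as forecast.

    X → L (k = 0.00590 /min)
    J + D → D + X (k = 44.0 /M/min)
    E + D + X → D + Q (k = 12.0 /M²/min)

In south-east, kq applied to the mean [E] and mean X of the second half-hour gives a gain of 15 percentage points, and the flask gains 14 points. The neighbouring flask is south-east with 0.40 M of J, so E stands at 0.250 equiv to J. There [X] stays above the [E] charged even at the end, and I freeze X at the mean of the full J charge and its end value, 52.6%. In my reckoning E then decays exponentially, and Q comes to 24.1%. That flask gives 23.6%, with 5.5% of its E left.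

The readings come from a simulation for an exercise; scatter was added.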